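**Retrosynthetic overview**

- The target is (2S)-2-(3,4-dimethoxyphenyl)-8-hydroxy-5,6,7-trimethoxychroman-4-one. The last operations free the 8-OH from a benzyl ether and the C4 ketone from a 4-silyloxy-2H-chromene.
- The strategy rests on the pyranone ring C (O1–C2–C3–C4–C4a–C8a): its C3–C4 bond is the α-bond of the C4 aryl ketone. Written as the enol silyl ether it becomes a C3=C4 alkene, which is cut by ring-closing metathesis between a vinyl group on C2 and a 1-silyloxyvinyl group on C4a.
- The metathesis diene comes from the corresponding aryl methyl ketone by soft enolisation. Its O1–C2 bond and the (S) centre come from an iridium-catalysed branched-selective allylic etherification of phenol 6 with cinnamyl carbonate 10.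
- Phenol 6 is made from acetophenone 1 by Duff formylation, Dakin oxidation and selective 3-O-benzylation; carbonate 10 is made from cinnamate ester 7 by reduction and acylation.
- Rings A and B are bought; ring C is the only ring formed, in step 8.

Key step: step 8

Assumption: by analogy with the usual sense of induction of cyclometalated iridium–phosphoramidite catalysts with heteroatom nucleophiles and aryl-substituted allyl carbonates, the (Sa,Sc,Sc) ligand is taken to give the (S)-ether; the mirror-image ligand would be used if the first run shows the opposite sense.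

**Route**

Step 1
Reactants: 1 1-(6-hydroxy-2,3,4-trimethoxyphenyl)ethan-1-one
Product: 3 3-acetyl-2-hydroxy-4,5,6-trimethoxybenzaldehyde, via aryl aldimine 2 (not isolated)
Conditions: hexamethylenetetramine (3 equiv), CF3CO2H, 85 °C; then 3 M aq. HCl, 60 °C
Reagents that add atoms: hexamethylenetetramine C1N2CN3CN1CN(C2)C3; water O
Why: Duff formylation: the HMTA-derived iminium ion attacks the only unsubstituted ring carbon (ortho to the free phenol, para to a methoxy group), and internal redox followed by acid hydrolysis of aldimine 2 should give the salicylaldehyde without touching the methyl ketone.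

Step 2
Reactants: 3 3-acetyl-2-hydroxy-4,5,6-trimethoxybenzaldehyde
Product: 5 1-(2,3-dihydroxy-4,5,6-trimethoxyphenyl)ethan-1-one, via aryl formate 4 (not isolated)
Conditions: 30% aq. H2O2 (1.5 equiv), cat. H2SO4, MeOH, 0 °C to rt, N2; NaHSO3 quench
Reagents that add atoms: hydrogen peroxide OO
Why: Dakin oxidation in its acid-catalysed form: the peroxide adduct of the aldehyde rearranges by migration of the electron-rich aryl group to formate 4, which is methanolysed in situ, while the far less electrophilic methyl ketone does not react and the acidic medium spares the oxidisable catechol.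

Step 3
Reactants: 5 1-(2,3-dihydroxy-4,5,6-trimethoxyphenyl)ethan-1-one
Product: 6 1-[3-(benzyloxy)-2-hydroxy-4,5,6-trimethoxyphenyl]ethan-1-one
Conditions: BnBr (1.05 equiv), K2CO3 (1.1 equiv), degassed acetone, rt to 45 °C, N2
Reagents that add atoms: benzyl bromide BrCc1ccccc1
Why: Williamson etherification under chelation control: the 2-OH is held in the hydrogen bond to the acetyl carbonyl and its phenoxide is delocalised into that carbonyl, so one equivalent of benzyl bromide should alkylate the 3-OH, as is usual for 2,3-dihydroxyaryl ketones.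

Step 4
Reactants: 7 methyl (E)-3-(3,4-dimethoxyphenyl)prop-2-enoate
Product: 9 (E)-3-(3,4-dimethoxyphenyl)prop-2-en-1-ol, via cinnamaldehyde 8 (not isolated)
Conditions: DIBAL-H (2.5 equiv), CH2Cl2, −78 to 0 °C; aq. Rochelle salt
Reagents that add atoms: none
Why: DIBAL-H reduces the conjugated ester in a 1,2-sense through enal 8 to the allylic alcohol and leaves the C=C bond intact.

Step 5
Reactants: 9 (E)-3-(3,4-dimethoxyphenyl)prop-2-en-1-ol
Product: 10 (E)-3-(3,4-dimethoxyphenyl)prop-2-en-1-yl methyl carbonate
Conditions: ClCO2Me (1.5 equiv), pyridine (2 equiv), CH2Cl2, 0 °C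
Reagents that add atoms: methyl chloroformate COC(=O)Cl
Why: O-acylation of the primary allylic alcohol with a chloroformate gives the carbonate leaving group that iridium allyl chemistry requires.

Step 6
Reactants: 6 1-[3-(benzyloxy)-2-hydroxy-4,5,6-trimethoxyphenyl]ethan-1-one; 10 (E)-3-(3,4-dimethoxyphenyl)prop-2-en-1-yl methyl carbonate
Product: 12 1-[3-(benzyloxy)-2-{[(1S)-1-(3,4-dimethoxyphenyl)prop-2-en-1-yl]oxy}-4,5,6-trimethoxyphenyl]ethan-1-one, via lithium aryloxide 11 (not isolated)
Conditions: 6, LiHMDS (1.0 equiv), THF, 0 °C; then 10 (1.3 equiv), [Ir(cod)Cl]2 (2 mol %), (Sa,Sc,Sc)-binaphthol N,N-bis(1-phenylethyl)phosphoramidite (4 mol %, pre-activated with n-PrNH2, volatiles removed), THF, rt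
Reagents that add atoms: none
Why: Iridium-catalysed asymmetric allylic etherification: the cyclometalated Ir–phosphoramidite ionises the carbonate to an allyl complex, and the aryloxide attacks the aryl-bearing terminus anti to iridium, so the branched ether forms and the ligand-controlled face selection sets C2 as (S); C-allylation is excluded because every ortho and para position of the aryloxide is substituted.

Step 7
Reactants: 12 1-[3-(benzyloxy)-2-{[(1S)-1-(3,4-dimethoxyphenyl)prop-2-en-1-yl]oxy}-4,5,6-trimethoxyphenyl]ethan-1-one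
Product: 13 {[1-(3-(benzyloxy)-2-{[(1S)-1-(3,4-dimethoxyphenyl)prop-2-en-1-yl]oxy}-4,5,6-trimethoxyphenyl)ethenyl]oxy}(tert-butyl)dimethylsilane
Conditions: TBSOTf (1.5 equiv), Et3N (3 equiv), CH2Cl2, 0 °C to rt; NaHCO3 work-up, Et3N-deactivated silica
Reagents that add atoms: tert-butyldimethylsilyl trifluoromethanesulfonate CC(C)(C)[Si](C)(C)OS(=O)(=O)C(F)(F)F
Why: Soft enolisation of the aryl methyl ketone (silyl triflate and amine) gives the enol silyl ether without a strong base, so the doubly activated C2–H of the allylic benzylic ether is neither deprotonated nor set up for Wittig rearrangement and the stereocentre is untouched.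

Step 8
Reactants: 13 {[1-(3-(benzyloxy)-2-{[(1S)-1-(3,4-dimethoxyphenyl)prop-2-en-1-yl]oxy}-4,5,6-trimethoxyphenyl)ethenyl]oxy}(tert-butyl)dimethylsilane
Product: 14 (2S)-8-(benzyloxy)-4-[(tert-butyldimethylsilyl)oxy]-2-(3,4-dimethoxyphenyl)-5,6,7-trimethoxy-2H-chromene
Conditions: (H2IMes)(PCy3)Cl2Ru=CHPh (second-generation Grubbs catalyst, 10 mol %), 1,4-benzoquinone (20 mol %), toluene (5 mM), 70 °C, Ar sparge, short reaction time
Reagents that add atoms: none
Why: Ring-closing olefin metathesis of an enol silyl ether: the ruthenium benzylidene loads onto the monosubstituted C2 vinyl group (the 1,1-disubstituted, electron-rich enol ether loads far more slowly), the alkylidene now at C3 undergoes intramolecular [2+2] cycloaddition with the CH2=C(OTBS) unit, and cycloreversion forms C3=C4 and expels Ru=CH2, which carries the chain with loss of ethylene. The closest known reaction type is the enol silyl ether–ene ring-closing metathesis that gives cyclic silyl enol ethers and 4-silyloxy-1,2-dihydroquinolines from ortho-(1-silyloxyvinyl)aryl allyl amines. The six-membered pyran ring (O1–C2–C3–C4–C4a–C8a) closes by C3=C4 bond formation between two alkenes held ortho on the arene, so cyclisation should outrun cross-metathesis at high dilution. No stereocentre is formed, and C2, set in step 6, is a spectator. The selectivity needed is against ruthenium hydride-mediated migration of the C2 vinyl double bond (which would erase C2) and against a Fischer carbene dead end; benzoquinone and a short reaction time deal with the first, and the ring-size-dictated orientation of the metallacycle, which keeps the oxygen-bearing carbon in the ring and releases only Ru=CH2, deals with the second.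

Step 9
Reactants: 14 (2S)-8-(benzyloxy)-4-[(tert-butyldimethylsilyl)oxy]-2-(3,4-dimethoxyphenyl)-5,6,7-trimethoxy-2H-chromene
Product: 15 (2S)-8-(benzyloxy)-2-(3,4-dimethoxyphenyl)-5,6,7-trimethoxychroman-4-one
Conditions: 1 M aq. HCl, THF, 0 °C to rt
Reagents that add atoms: none
Why: Acid-catalysed hydrolysis of the enol silyl ether (protonation at C3, loss of silanol) unveils the C4 ketone without ever forming the enolate, which could open the pyranone ring by β-elimination of the C8a phenoxide and racemise C2.

Step 10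
Reactants: 15 (2S)-8-(benzyloxy)-2-(3,4-dimethoxyphenyl)-5,6,7-trimethoxychroman-4-one
Product: 16 (2S)-2-(3,4-dimethoxyphenyl)-8-hydroxy-5,6,7-trimethoxychroman-4-one
Conditions: H2 (1 atm), 10% Pd/C, EtOAc, rt, stopped at full conversion
Reagents that add atoms: none
Why: Catalytic hydrogenolysis should cleave the benzyl aryl ether much faster than the cyclic benzylic C2–O1 bond or the aryl ketone, freeing the 8-OH without touching C2.

**Compound list**

1 | 1-(6-hydroxy-2,3,4-trimethoxyphenyl)ethan-1-one | CC(=O)c1c(O)cc(OC)c(OC)c1OC | starting material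
2 | 1-[2-hydroxy-3-(iminomethyl)-4,5,6-trimethoxyphenyl]ethan-1-one (aldimine, present as its iminium salt) | CC(=O)c1c(O)c(C=N)c(OC)c(OC)c1OC | intermediate
3 | 3-acetyl-2-hydroxy-4,5,6-trimethoxybenzaldehyde | CC(=O)c1c(O)c(C=O)c(OC)c(OC)c1OC | intermediate
4 | 3-acetyl-2-hydroxy-4,5,6-trimethoxyphenyl formate | CC(=O)c1c(O)c(OC=O)c(OC)c(OC)c1OC | intermediate
5 | 1-(2,3-dihydroxy-4,5,6-trimethoxyphenyl)ethan-1-one | CC(=O)c1c(O)c(O)c(OC)c(OC)c1OC | intermediate
6 | 1-[3-(benzyloxy)-2-hydroxy-4,5,6-trimethoxyphenyl]ethan-1-one | CC(=O)c1c(O)c(OCc2ccccc2)c(OC)c(OC)c1OC | intermediate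
7 | methyl (E)-3-(3,4-dimethoxyphenyl)prop-2-enoate | COC(=O)/C=C/c1ccc(OC)c(OC)c1 | starting material
8 | (E)-3-(3,4-dimethoxyphenyl)prop-2-enal | O=C/C=C/c1ccc(OC)c(OC)c1 | intermediate
9 | (E)-3-(3,4-dimethoxyphenyl)prop-2-en-1-ol | OC/C=C/c1ccc(OC)c(OC)c1 | intermediate
10 | (E)-3-(3,4-dimethoxyphenyl)prop-2-en-1-yl methyl carbonate | COC(=O)OC/C=C/c1ccc(OC)c(OC)c1 | intermediate
11 | lithium 2-acetyl-6-(benzyloxy)-3,4,5-trimethoxyphenolate | [Li+].CC(=O)c1c([O-])c(OCc2ccccc2)c(OC)c(OC)c1OC | intermediate
12 | 1-[3-(benzyloxy)-2-{[(1S)-1-(3,4-dimethoxyphenyl)prop-2-en-1-yl]oxy}-4,5,6-trimethoxyphenyl]ethan-1-one | COc1ccc([C@H](C=C)Oc2c(C(C)=O)c(OC)c(OC)c(OC)c2OCc2ccccc2)cc1OC | intermediate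
13 | {[1-(3-(benzyloxy)-2-{[(1S)-1-(3,4-dimethoxyphenyl)prop-2-en-1-yl]oxy}-4,5,6-trimethoxyphenyl)ethenyl]oxy}(tert-butyl)dimethylsilane | COc1ccc([C@H](C=C)Oc2c(C(=C)O[Si](C)(C)C(C)(C)C)c(OC)c(OC)c(OC)c2OCc2ccccc2)cc1OC | intermediate
14 | (2S)-8-(benzyloxy)-4-[(tert-butyldimethylsilyl)oxy]-2-(3,4-dimethoxyphenyl)-5,6,7-trimethoxy-2H-chromene | COc1ccc([C@@H]2C=C(O[Si](C)(C)C(C)(C)C)c3c(c(OCc4ccccc4)c(OC)c(OC)c3OC)O2)cc1OC | intermediate
15 | (2S)-8-(benzyloxy)-2-(3,4-dimethoxyphenyl)-5,6,7-trimethoxychroman-4-one | COc1ccc([C@@H]2CC(=O)c3c(c(OCc4ccccc4)c(OC)c(OC)c3OC)O2)cc1OC | intermediate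
16 | (2S)-2-(3,4-dimethoxyphenyl)-8-hydroxy-5,6,7-trimethoxychroman-4-one | COc1ccc([C@@H]2CC(=O)c3c(c(O)c(OC)c(OC)c3OC)O2)cc1OC | target

**Step count**

Total steps: 10. Longest linear sequence: 8 steps (steps 1, 2, 3, 6, 7, 8, 9, 10, from 1 to 16).

**Steps most likely to fail**

1. Step 8 (ring-closing metathesis). Ring closure onto the twisted, doubly ortho-flanked 1,1-disubstituted enol silyl ether may be slower than catalyst decomposition. Ruthenium hydrides formed on decomposition could then move the C2 vinyl double bond into conjugation and erase the stereocentre, or the enol silyl ether could be lost on prolonged heating. The fallback builds ring C by a different bond, the C2–aryl bond. It sets out from 6: condensation with N,N-dimethylformamide dimethyl acetal (toluene, 100 °C) should give the enaminone (E)-1-[3-(benzyloxy)-2-hydroxy-4,5,6-trimethoxyphenyl]-3-(dimethylamino)prop-2-en-1-one F1. Acid (HCl, CH2Cl2) should cyclise it with loss of dimethylamine to 8-(benzyloxy)-5,6,7-trimethoxy-4H-chromen-4-one F2. A palladium(II)/chiral pyridine–oxazoline-catalysed conjugate addition of 3,4-dimethoxyphenylboronic acid (Pd(OCOCF3)2, the t-BuPyOX antipode that gives the 2S product, NH4PF6, H2O, 1,2-dichloroethane, 60 °C) should then give 15, where the route is rejoined before step 10.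

2. Step 6 (allylic etherification). The chelated, 2,6-disubstituted aryloxide may attack the allyl complex slowly. The product ether, which carries an electron-rich aryl group and a stabilised aryloxide leaving group, may re-ionise on iridium, with erosion of enantiopurity and leakage to the linear ether. The fallback replaces catalytic C–O formation by a stereospecific substitution and sets out from 6.
 - Friedel–Crafts acylation of 1,2-dimethoxybenzene with 3-chloropropanoyl chloride (AlCl3, CH2Cl2, 0 °C) should give 3-chloro-1-(3,4-dimethoxyphenyl)propan-1-one F3.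
 - Oxazaborolidine (CBS) reduction ((S)-Me-CBS, BH3·SMe2, THF) should give (R)-3-chloro-1-(3,4-dimethoxyphenyl)propan-1-ol F4.
 - Displacement with sodium phenylselenide (PhSeSePh, NaBH4, EtOH) should give (R)-1-(3,4-dimethoxyphenyl)-3-(phenylselanyl)propan-1-ol F5.
 - Mitsunobu reaction of F5 with 6 (PPh3, DIAD, THF, 0 °C) should proceed with inversion to 1-[3-(benzyloxy)-2-{[(1S)-1-(3,4-dimethoxyphenyl)-3-(phenylselanyl)propyl]oxy}-4,5,6-trimethoxyphenyl]ethan-1-one F6.
 - Oxidation (H2O2, pyridine, CH2Cl2, 0 °C to rt) should give the selenoxide 1-[3-(benzyloxy)-2-{[(1S)-1-(3,4-dimethoxyphenyl)-3-(phenylseleninyl)propyl]oxy}-4,5,6-trimethoxyphenyl]ethan-1-one F7, which is not isolated and should undergo syn-elimination to the terminal alkene 12, where the route is rejoined before step 7.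

3. Step 3 (mono-benzylation). Regiocontrol may be lost, with alkylation of the chelated 2-OH or of both hydroxyl groups, and the electron-rich catechol may autoxidise under base. The fallback is exhaustive protection followed by selective deprotection and sets out from 5. Excess benzyl bromide (K2CO3, DMF, 60 °C) should give 1-[2,3-bis(benzyloxy)-4,5,6-trimethoxyphenyl]ethan-1-one F8. Magnesium bromide etherate (toluene/Et2O, 70 °C) should then remove only the benzyl group ortho to the acetyl group through the magnesium chelate, giving 6, where the route is rejoined before step 6.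

**Further compounds**

F1 | step 8 | (E)-1-[3-(benzyloxy)-2-hydroxy-4,5,6-trimethoxyphenyl]-3-(dimethylamino)prop-2-en-1-one | CN(C)/C=C/C(=O)c1c(O)c(OCc2ccccc2)c(OC)c(OC)c1OC
F2 | step 8 | 8-(benzyloxy)-5,6,7-trimethoxy-4H-chromen-4-one | O=c1ccoc2c(OCc3ccccc3)c(OC)c(OC)c(OC)c12
F3 | step 6 | 3-chloro-1-(3,4-dimethoxyphenyl)propan-1-one | COc1ccc(C(=O)CCCl)cc1OC
F4 | step 6 | (R)-3-chloro-1-(3,4-dimethoxyphenyl)propan-1-ol | O[C@H](CCCl)c1ccc(OC)c(OC)c1
F5 | step 6 | (R)-1-(3,4-dimethoxyphenyl)-3-(phenylselanyl)propan-1-ol | O[C@H](CC[Se]c1ccccc1)c1ccc(OC)c(OC)c1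
F6 | step 6 | 1-[3-(benzyloxy)-2-{[(1S)-1-(3,4-dimethoxyphenyl)-3-(phenylselanyl)propyl]oxy}-4,5,6-trimethoxyphenyl]ethan-1-one | COc1ccc([C@H](CC[Se]c2ccccc2)Oc2c(C(C)=O)c(OC)c(OC)c(OC)c2OCc2ccccc2)cc1OC
F7 | step 6 | 1-[3-(benzyloxy)-2-{[(1S)-1-(3,4-dimethoxyphenyl)-3-(phenylseleninyl)propyl]oxy}-4,5,6-trimethoxyphenyl]ethan-1-one | COc1ccc([C@H](CC[Se](=O)c2ccccc2)Oc2c(C(C)=O)c(OC)c(OC)c(OC)c2OCc2ccccc2)cc1OC
F8 | step 3 | 1-[2,3-bis(benzyloxy)-4,5,6-trimethoxyphenyl]ethan-1-one | CC(=O)c1c(OCc2ccccc2)c(OCc2ccccc2)c(OC)c(OC)c1OC
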